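A stall at 23.2% reacted, the mean of electrophile lost and target found at the last readings of amber and blue, is the number to explain in these flasks.

| flask | electrophile | nucleophile | free base | remark | time |
|---|---|---|---|---|---|
| amber | 0.17 M | 0.204 M | 0.094 M | run made earlier |  |
| blue | 0.17 M | 0.204 M | 0.23 M | run made earlier |  |
| dawn | 0.17 M | 0.204 M | 0.0850 M |  | 5.0 min |
| dusk | 0.17 M | 0.204 M | 0.130 M |  | 5.0 min |
| summer | 0.17 M | 0.204 M | 0.190 M |  | 5.0 min |

| run | time / min | electrophile / % | target / % |
|---|---|---|---|
| amber | 0.250 | 90.6 | 10.0 |
| amber | 0.833 | 82.4 | 17.0 |
| amber | 1.33 | 82.0 | 20.2 |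
| amber | 2.00 | 80.0 | 20.2 |
| amber | 3.00 | 76.0 | 23.2 |
| amber | 4.00 | 76.4 | 23.4 |
| amber | 5.00 | 76.2 | 22.8 |
| blue | 0.417 | 86.9 | 12.5 |
| blue | 0.667 | 84.4 | 14.8 |
| blue | 1.00 | 82.7 | 16.5 |
| blue | 1.33 | 80.5 | 20.8 |
| blue | 2.00 | 80.3 | 21.2 |
| blue | 3.00 | 78.0 | 22.3 |
| blue | 5.00 | 76.9 | 23.1 |

(scatter of a reading: 1 percentage point)

1. part of the electrophile that has reacted at the end, dawn
2. part of the electrophile that has reacted at the end, dusk
3. part of the electrophile that has reacted at the end, summer
4. what raising the concentration of free base from its lowest to its highest value here does to the part of the electrophile that has reacted (changes below 5 percentage points count as none) (it falls / no change / it rises)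

Read row against row, amber and blue, whose free base differs by a factor of 2.45, agree within the scatter of 1 percentage point: target stands at 20.2% against 21.2% at 2.00 min, then 22.8% against 23.1% at 5.00 min. Read down its column, amber's target stays flat from 3.00 min, although a one-to-one reaction accounts for 0.0394 M of the 0.204 M of nucleophile charged.

The reckoning here supposes that the unmeasured nucleophile is also lost to a reaction with itself, second order in nucleophile, while target forms first order in each partner, and that the flask stops where [nucleophile] reaches zero. Integrating the two uses against each other, the decades by which [electrophile] falls equal the common logarithm of (1 + g[nucleophile]/[electrophile], both as charged) divided by g. The stall is worth 0.115 decades, and since that logarithm changes slowly with g, starting it at 10 gives 9.72 for the competition number g, the selectivity factor of loss over capture less one. Free base does not enter this expression, so by this reckoning dawn, dusk and summer each come to 23.0%, with no change.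

The forecast gives 23.5% (21% to 26%) for dawn, 23.5% (21.5% to 25.5%) for dusk, 23.5% (21.5% to 25.5%) for summer, and no change, holding that “The stall is therefore not set by the free base over this range”; its figure for dusk stands higher than the reckoning's 23.0%.

The flasks give 23.8% in dawn, 23.4% in dusk and 23.2% in summer, a change of −0.59 points across the free base, which counts as no change.

    electrophile + nucleophile → acid set free + target (k = 0.0721 /M/s)
    nucleophile + acid set free ⇌ protonated nucleophile, settled at all times (K = 120 /M)
    acid set free + free base ⇌ salt of the base (K = 13000 /M, k = 4.35 /M/s)
    2 nucleophile → self-condensation product (k = 0.395 /M/s)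

At 5.00 min dusk holds 0.39% of its nucleophile against 77% of its electrophile, beside 0.0817 M of self-condensation product, and the nucleophile, though charged in excess, is the first to run out; g had put dusk at 23.0%. A neighbouring flask, like dusk but with 0.82 M of nucleophile, 4.82 equiv, comes by the same g to 32.8%, and it gives 34.2%, ending with 0.14% of its nucleophile.

(The readings are calculated from invented constants, and the scatter is random.)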